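**Assumptions**

- The catalyst antipode that exposes the required face of C10 is taken to be the one derived from (R)-α,α-diphenylprolinol, by analogy with its sense of induction towards other dienophiles bound through a carbonyl and an α-C–H; if the sense were the reverse, the (S)-catalyst would be used with no other change.
- In 5–9 the C6 and C7 configurations are drawn as the expected major ones (reagent approach from the convex β face); both centres are erased or equilibrated in steps 6 and 7, so any mixture there is carried through.

Convention: eudesmane numbering; β is the face of the C10 methyl; intermediates without C15 are named as 15-noreudesmanes.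

## Structural features

The target is the (E)-4-hydroxycinnamate of a eudesmane alcohol: a trans-fused decalin in which ring A (C1–C5, C10) carries an exocyclic methylidene at C4 (C4=C15) and ring B (C5–C10) carries the ester oxygen at C6 and an isopropyl group at C7, the rings sharing the C5–C10 bond and C10 bearing the angular methyl. Four stereocentres stand in a row: C10 (quaternary), C5, C6 and C7. With the methyl axial (β), H5 is α, the C6 oxygen is α and the isopropyl is β, so every ring B substituent except the methyl is equatorial; once C10 is fixed, C5, C6 and C7 correspond to the thermodynamically preferred arrangement. The fragile groups are the 1,1-disubstituted alkene, which is allylic to C5 and would move into conjugation with any C6 carbonyl, and the enoate ester with its free phenol, which tolerates neither hydride, dissolving metal, hydrogenation nor strong base. Every intermediate with oxygen at both C4 and C6 has a further hazard: when one is a carbonyl and the other a leaving group, enolisation at C5 invites β-elimination. The real difficulty is the absolute configuration of the all-carbon quaternary centre C10 and its trans relationship to C5, not the ester. The key step exploits the fact that ring B (oxygen at C6, isopropyl at C7, methyl at C10) has the substitution pattern of 2-isopropyl-5-methyl-1,4-benzoquinone, whose methyl-bearing C5=C10 alkene can take up a four-carbon 1-oxygenated diene to form C1–C10, C4–C5, ring A, the quaternary centre and a C4 oxygen in one operation.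

## Logic of the disconnections

19 ⇒ 18. The aryl O–acetyl bond is cut. The phenol has to be masked during acylation, oxidation and methylenation. The forward step must cleave an aryl acetate without touching the hindered secondary enoate.

18 ⇒ 17. The C4=C15 double bond is cut to a C4 ketone. The exocyclic alkene is the most migration-prone group and is therefore installed last on the skeleton. The forward step needs a non-basic methylenation that spares two esters and a β-acyloxy ketone.

17 ⇒ 16 ⇒ 15. The C4 oxidation level and the O–Si bond are retraced, so that C4 carries the silyl ether that comes from the diene. The demand is desilylation under conditions that leave both esters in place and do not provoke acyl migration.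

15 ⇒ 11 + 13 (through 14); 13 ⇒ 12. The ester C6–O–C(=O) bond is cut. Using the final acyl group as the C6 protecting group during the C4 operations saves a protect/deprotect pair and makes the route convergent. The forward step must acylate a hindered equatorial alcohol.

11 ⇒ 10. The C6–H bond is cut to a ketone. The equatorial alcohol is the thermodynamic one, so the forward reduction must be under thermodynamic control; hydride attack would be steered by the axial C10 methyl to the axial alcohol.

10 ⇒ 9. The C5–H and C7–H bonds are retraced to their epimers. This lets the cis fusion of the cycloadduct and an uncontrolled C7 centre be corrected in one equilibration. The demand is enolisation at C5 without loss of the C4 silyloxy group.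

9 ⇒ 8 ⇒ 6 (through 7) ⇒ 5 ⇒ 4. These are functional-group changes only: the C6 alcohol/ketone pair tells C6 from C9, the two C–O bonds at C9 are removed, and two C=C bonds are saturated. The simplification is that 4 holds every skeletal carbon of the terpene. The demand is a site-selective reduction of one of two enone carbonyls.

4 ⇒ 2 + 3. The C1–C10 and C4–C5 bonds are cut (retro-cycloaddition). This removes ring A, the quaternary centre and three stereocentres and leaves two simple achiral components. The forward step must choose the methyl-bearing alkene of 3, the orientation that puts the oxygenated diene carbon on C5, and one face of C10.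

2 ⇒ 1. The O–Si bond is cut with tautomerisation; the diene comes from an enal in one step.

## Other disconnections considered

Alternative 1: The cut is through the whole bicycle, back to acyclic (2E,6E)-farnesyl diphosphate A2. A class 1 sesquiterpene synthase would ionise A2, close the ten-membered ring, shift a hydride, capture water at C6 and close C5–C10 transannularly, giving junenol A1 with the exocyclic alkene in place.
- In its favour: one enzymatic step to A1 and then acylation and deprotection. In step economy it is clearly better than the chosen plan. It is also better on stereocontrol: the enzyme would deliver the trans fusion and the equatorial alcohol directly, whereas the chosen plan needs an equilibration (step 7) and a thermodynamic reduction (step 8).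
- Against it here: it needs a synthase with exactly this product specificity, expressed in usable amounts, and a supply of A2 or an engineered host. Terpene synthases commonly give product mixtures, and only one enantiomeric series is accessible.
- Comparison: the mechanism is a cationic cascade steered by an active site, against a pericyclic step steered by a small catalyst available in both antipodes. The chosen plan is longer but uses only bench reagents and purchasable starting materials.

Alternative 2: The cut is at C10–C14 and C5–C6, with ring B closed later at C7–C8. A copper–phosphoramidite-catalysed conjugate methylation of 3-allylcyclohex-2-enone A4 would set C10, and the resulting aluminium enolate would be trapped by 2-isopropylacrolein A5 to give aldol adduct A3.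
- In its favour: the C4 ketone is present from the start, no C9 oxygen has to be removed, and the C6 oxygen arrives at the right oxidation level. About eight steps in all would be needed (metathesis with a second-generation Grubbs catalyst, hydrogenation, methylenation, acylation), so step economy is better than in the chosen plan. The way C10 is set (chiral catalyst, intermolecular) is the equal of the chosen plan.
- Against it: C5 must be set by an enolate that distinguishes methyl from allyl on the neighbouring quaternary carbon, and C6 by a kinetic aldol with an α-branched enal. C7 would depend on a directed hydrogenation (for example with [Ir(cod)(py)(PCy3)]PF6). The β-hydroxy ketone A3 is open to retro-aldol and dehydration.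
- Comparison: the chosen plan is longer, but its three ring B centres all come from thermodynamic control; the alternative is shorter but sets them kinetically.

Alternative 3: The cut is at C5–C10 and C1–C2 of an open-chain triene that carries a 2-silyloxydiene and a vinyl sulfone. Heating would close rings A and B together to the trans-decalin silyl enol ether A6.
- In its favour: two rings and the trans fusion in one step, where the chosen plan closes one ring and corrects the fusion afterwards; on structure it is the better disconnection. The C4 oxygen emerges as a regiodefined enol ether and there is no surplus oxygen at C9.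
- Against it: the precursor must already hold the C6 and C7 stereocentres, which means a long linear preparation. The dienophile is trisubstituted, carries its methyl on the carbon that must become quaternary and is activated at the other carbon. The cis/trans ratio of such cyclisations is not secure, and the sulfone must be removed afterwards.
- Comparison: absolute control is by substrate in the alternative and by catalyst in the chosen plan, which is equal in principle. The alternative would cost more steps overall, so step economy favours the chosen plan.

Key step: step 2

## Steps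

Step 1
Reactants: 1 crotonaldehyde
Product: 2 (E)-1-(tert-butyldimethylsilyloxy)buta-1,3-diene
Conditions: TBSOTf, Et3N, Et2O, 0 → 23 °C; distillation
Reagents that add atoms: tert-butyldimethylsilyl triflate, CC(C)(C)[Si](C)(C)OS(=O)(=O)C(F)(F)F
Why: O-silylation of the enal followed by γ-deprotonation with the amine (vinylogous silyl enol ether formation) should give mainly the E dienol ether; any Z isomer is a poor diene and should not interfere.

Step 2
Reactants: 2 (E)-1-(tert-butyldimethylsilyloxy)buta-1,3-diene; 3 thymoquinone
Product: 4 4α-(tert-butyldimethylsilyloxy)-5βH-15-noreudesma-2,7-diene-6,9-dione (cis-fused)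
Conditions: (R)-3,3-diphenyl-1-(2-methylphenyl)tetrahydro-1H,3H-pyrrolo[1,2-c][1,3,2]oxazaborole (20 mol %), HN(SO2CF3)2 (18 mol %), CH2Cl2, −78 °C, 2 (1.5 equiv) added slowly; cold non-basic work-up
Reagents that add atoms: none
Why: The protonated oxazaborolidine binds the C6 carbonyl through the oxygen lone pair on the C5–H side (the other side faces the isopropyl-bearing C7), with the C5–H held near the ring oxygen of the catalyst, so C10 becomes the electrophilic β-carbon of the C5=C10 alkene. The CH2 terminus of 2, which carries the largest HOMO coefficient, bonds first to C10 and the silyloxy-bearing terminus closes onto C5 in a concerted, asynchronous [4+2] cycloaddition; the closest known reaction type is the oxazaborolidinium-catalysed Diels–Alder reaction of alkylated 1,4-benzoquinones with oxygenated dienes. Ring A is closed by suprafacial–suprafacial cycloaddition across the quinone alkene, which fuses the new six-membered ring cis to ring B. C10 is set by the catalyst, whose aryl group shields one face of the bound quinone; C5 follows from the suprafacial addition (H5 cis to the C10 methyl); C4 follows from the E geometry of 2 and the endo transition state, which places the silyloxy group trans to H5 and to the methyl. Site selectivity between the two quinone alkenes rests on sterics, because binding at the C9 carbonyl on its C8–H side would require bond formation at the isopropyl-bearing C7. Regioselectivity rests on Lewis-acid control, and the low temperature should suppress the uncatalysed reaction, which may prefer the opposite orientation. The C4 centre and the cis fusion are provisional (C4 becomes sp2, C5 is inverted in step 7), so only the C10 configuration has to survive to the end.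

Step 3
Reactants: 4 4α-(tert-butyldimethylsilyloxy)-5βH-15-noreudesma-2,7-diene-6,9-dione
Product: 5 4α-(tert-butyldimethylsilyloxy)-6α-hydroxy-5βH-15-noreudesma-2,7-dien-9-one
Conditions: NaBH4 (0.3 equiv, titrated), CeCl3·7H2O, MeOH/CH2Cl2, −78 °C
Reagents that add atoms: none
Why: Luche reduction adds hydride 1,2 to the C6 carbonyl, which should be the more reactive one because C9 is a β-alkylated enone carbonyl flanked by the quaternary C10; attack from the convex β face should give the 6α-alcohol, a centre that is reoxidised later. Reducing C6 at once also removes the β-silyloxy ketone, so the C4 oxygen can no longer be lost by elimination.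

Step 4
Reactants: 5 4α-(tert-butyldimethylsilyloxy)-6α-hydroxy-5βH-15-noreudesma-2,7-dien-9-one
Product: 6 4α-(tert-butyldimethylsilyloxy)-6α-hydroxy-5βH,7βH-15-noreudesman-9-one (isopropyl α)
Conditions: H2 (1 atm), Pd/C (5 % palladium on carbon), EtOAc, 23 °C
Reagents that add atoms: none
Why: Heterogeneous catalytic hydrogenation saturates the cis-disubstituted C2=C3 alkene and the enone C7=C8 bond; delivery from the convex β face should place the isopropyl group α, which is corrected in step 7.

Step 5
Reactants: 6 4α-(tert-butyldimethylsilyloxy)-6α-hydroxy-5βH,7βH-15-noreudesman-9-one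
Product: 8 4α-(tert-butyldimethylsilyloxy)-5βH,7βH-15-noreudesman-6α-ol, via C9 hydrazone 7 (not isolated)
Conditions: N2H4·H2O, AcOH (cat.), n-BuOH, 110 °C; evaporate; then KOtBu, DMSO, 23 → 60 °C
Reagents that add atoms: none
Why: Wolff–Kishner reduction in its low-temperature KOtBu/DMSO form: the hydrazone anion tautomerises to the diazene, loses N2 and is protonated; C9 is the only carbonyl present, and the mild second stage is chosen so that the silyl ether survives.

Step 6
Reactants: 8 4α-(tert-butyldimethylsilyloxy)-5βH,7βH-15-noreudesman-6α-ol
Product: 9 4α-(tert-butyldimethylsilyloxy)-5βH,7βH-15-noreudesman-6-one (cis-fused)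
Conditions: Dess–Martin periodinane, NaHCO3, CH2Cl2, 0 → 23 °C
Reagents that add atoms: none
Why: Dess–Martin oxidation of the secondary alcohol under buffered, non-basic conditions, so that the new β-silyloxy ketone is not enolised during its formation.

Step 7
Reactants: 9 4α-(tert-butyldimethylsilyloxy)-5βH,7βH-15-noreudesman-6-one
Product: 10 4α-(tert-butyldimethylsilyloxy)-5αH,7αH-15-noreudesman-6-one (trans-fused; isopropyl β)
Conditions: NaOMe (0.2 equiv), MeOH, 0 → 23 °C, stopped when the isomer ratio no longer changes; unconverted isomer recycled
Reagents that add atoms: none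
Why: Base-mediated epimerisation through the C5 and C7 enolates; under thermodynamic control the trans-fused chair–chair isomer with the isopropyl and silyloxy groups both equatorial should predominate, which sets C5 and C7 relative to C10. Catalytic base and low temperature are chosen to limit β-elimination of the silanol.

Step 8
Reactants: 10 4α-(tert-butyldimethylsilyloxy)-5αH,7αH-15-noreudesman-6-one
Product: 11 4α-(tert-butyldimethylsilyloxy)-5αH,7αH-15-noreudesman-6α-ol
Conditions: Li, NH3(l)/THF, EtOH, −78 → −33 °C; NH4Cl
Reagents that add atoms: none
Why: Dissolving-metal reduction of the ketone proceeds by stepwise electron transfer and protonation and should give the thermodynamically preferred equatorial 6α-alcohol; a hydride reagent would approach from the face away from the axial C10 methyl and give the axial epimer.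

Step 9
Reactants: 12 p-coumaric acid
Product: 13 (E)-3-(4-acetoxyphenyl)prop-2-enoic acid
Conditions: Ac2O, pyridine, 23 °C; then H2O
Reagents that add atoms: acetic anhydride, CC(=O)OC(C)=O
Why: O-acetylation of the phenol; any mixed anhydride at the carboxyl group is hydrolysed in the aqueous quench.

Step 10
Reactants: 11 4α-(tert-butyldimethylsilyloxy)-5αH,7αH-15-noreudesman-6α-ol; 13 (E)-3-(4-acetoxyphenyl)prop-2-enoic acid
Product: 15 4α-(tert-butyldimethylsilyloxy)-5αH,7αH-15-noreudesman-6α-yl (E)-3-(4-acetoxyphenyl)prop-2-enoate, via 4-acetoxycinnamoyl chloride 14 (not isolated)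
Conditions: 13, (COCl)2, DMF (cat.), CH2Cl2, 0 → 23 °C; evaporate; then 11, DMAP, Et3N, CH2Cl2, 23 → 40 °C
Reagents that add atoms: none
Why: Acid chloride formation and DMAP-catalysed acylation; the alcohol is hindered by the isopropyl group and the neighbouring silyl ether, so excess acyl chloride and gentle heating are planned, and O-acylation leaves the C6 configuration untouched.

Step 11
Reactants: 15 4α-(tert-butyldimethylsilyloxy)-5αH,7αH-15-noreudesman-6α-yl (E)-3-(4-acetoxyphenyl)prop-2-enoate
Product: 16 4α-hydroxy-5αH,7αH-15-noreudesman-6α-yl (E)-3-(4-acetoxyphenyl)prop-2-enoate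
Conditions: HF·pyridine, pyridine/THF, 0 → 23 °C
Reagents that add atoms: none
Why: Fluoride-mediated desilylation under weakly acidic conditions, which spare the aryl acetate and the enoate and should not promote acyl migration to the liberated C4 hydroxyl.

Step 12
Reactants: 16 4α-hydroxy-5αH,7αH-15-noreudesman-6α-yl (E)-3-(4-acetoxyphenyl)prop-2-enoate
Product: 17 4-oxo-5αH,7αH-15-noreudesman-6α-yl (E)-3-(4-acetoxyphenyl)prop-2-enoate
Conditions: Dess–Martin periodinane, NaHCO3, CH2Cl2, 23 °C
Reagents that add atoms: none
Why: Dess–Martin oxidation under neutral conditions, so that the β-acyloxy ketone is neither enolised nor eliminated and the trans C5 centre is kept.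

Step 13
Reactants: 17 4-oxo-5αH,7αH-15-noreudesman-6α-yl (E)-3-(4-acetoxyphenyl)prop-2-enoate
Product: 18 5αH,7αH-eudesm-4(15)-en-6α-yl (E)-3-(4-acetoxyphenyl)prop-2-enoate
Conditions: Zn, CH2Br2, TiCl4, THF/CH2Cl2, 0 → 23 °C (reagent pre-aged)
Reagents that add atoms: dibromomethane, BrCBr
Why: Takai–Lombardo methylenation: the zinc/titanium methylene reagent is oxophilic but non-basic, so it should convert the ketone into the methylidene without enolising C5, without expelling the β-acyloxy group and without attacking either ester.

Step 14
Reactants: 18 5αH,7αH-eudesm-4(15)-en-6α-yl (E)-3-(4-acetoxyphenyl)prop-2-enoate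
Product: 19 5αH,7αH-eudesm-4(15)-en-6α-yl (E)-3-(4-hydroxyphenyl)prop-2-enoate
Conditions: K2CO3 (0.5 equiv), MeOH, 0 °C, short reaction time; NH4Cl
Reagents that add atoms: none
Why: Transesterification of the aryl acetate, whose phenoxide leaving group makes it far more reactive than the hindered secondary enoate; the conditions are too mild to move the exocyclic alkene.

## Compound list

1 | crotonaldehyde, (E)-but-2-enal | C/C=C/C=O | starting material
2 | (E)-1-(tert-butyldimethylsilyloxy)buta-1,3-diene | C=C/C=C/O[Si](C)(C)C(C)(C)C | intermediate
3 | thymoquinone, 2-isopropyl-5-methyl-1,4-benzoquinone | CC1=CC(=O)C(C(C)C)=CC1=O | starting material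
4 | 4α-(tert-butyldimethylsilyloxy)-5βH-15-noreudesma-2,7-diene-6,9-dione (cis-fused adduct) | CC(C)(C)[Si](C)(C)O[C@@H]1C=CC[C@]2(C)C(=O)C=C(C(C)C)C(=O)[C@H]12 | intermediate
5 | 4α-(tert-butyldimethylsilyloxy)-6α-hydroxy-5βH-15-noreudesma-2,7-dien-9-one | CC(C)(C)[Si](C)(C)O[C@@H]1C=CC[C@]2(C)C(=O)C=C(C(C)C)[C@H](O)[C@H]12 | intermediate
6 | 4α-(tert-butyldimethylsilyloxy)-6α-hydroxy-5βH,7βH-15-noreudesman-9-one | CC(C)(C)[Si](C)(C)O[C@@H]1CCC[C@]2(C)C(=O)C[C@H](C(C)C)[C@H](O)[C@H]12 | intermediate
7 | C9 hydrazone of 6 | CC(C)(C)[Si](C)(C)O[C@@H]1CCC[C@]2(C)C(=NN)C[C@H](C(C)C)[C@H](O)[C@H]12 | intermediate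
8 | 4α-(tert-butyldimethylsilyloxy)-5βH,7βH-15-noreudesman-6α-ol | CC(C)(C)[Si](C)(C)O[C@@H]1CCC[C@]2(C)CC[C@H](C(C)C)[C@H](O)[C@H]12 | intermediate
9 | 4α-(tert-butyldimethylsilyloxy)-5βH,7βH-15-noreudesman-6-one (cis-fused) | CC(C)(C)[Si](C)(C)O[C@@H]1CCC[C@]2(C)CC[C@H](C(C)C)C(=O)[C@H]12 | intermediate
10 | 4α-(tert-butyldimethylsilyloxy)-5αH,7αH-15-noreudesman-6-one (trans-fused) | CC(C)(C)[Si](C)(C)O[C@@H]1CCC[C@]2(C)CC[C@@H](C(C)C)C(=O)[C@@H]12 | intermediate
11 | 4α-(tert-butyldimethylsilyloxy)-5αH,7αH-15-noreudesman-6α-ol | CC(C)(C)[Si](C)(C)O[C@@H]1CCC[C@]2(C)CC[C@@H](C(C)C)[C@H](O)[C@@H]12 | intermediate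
12 | p-coumaric acid, (E)-3-(4-hydroxyphenyl)prop-2-enoic acid | O=C(O)/C=C/c1ccc(O)cc1 | starting material
13 | (E)-3-(4-acetoxyphenyl)prop-2-enoic acid | CC(=O)Oc1ccc(/C=C/C(=O)O)cc1 | intermediate
14 | (E)-3-(4-acetoxyphenyl)prop-2-enoyl chloride | CC(=O)Oc1ccc(/C=C/C(=O)Cl)cc1 | intermediate
15 | 4α-(tert-butyldimethylsilyloxy)-5αH,7αH-15-noreudesman-6α-yl (E)-3-(4-acetoxyphenyl)prop-2-enoate | CC(C)(C)[Si](C)(C)O[C@@H]1CCC[C@]2(C)CC[C@@H](C(C)C)[C@H](OC(=O)/C=C/c3ccc(OC(C)=O)cc3)[C@@H]12 | intermediate
16 | 4α-hydroxy-5αH,7αH-15-noreudesman-6α-yl (E)-3-(4-acetoxyphenyl)prop-2-enoate | O[C@@H]1CCC[C@]2(C)CC[C@@H](C(C)C)[C@H](OC(=O)/C=C/c3ccc(OC(C)=O)cc3)[C@@H]12 | intermediate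
17 | 4-oxo-5αH,7αH-15-noreudesman-6α-yl (E)-3-(4-acetoxyphenyl)prop-2-enoate | O=C1CCC[C@]2(C)CC[C@@H](C(C)C)[C@H](OC(=O)/C=C/c3ccc(OC(C)=O)cc3)[C@@H]12 | intermediate
18 | 5αH,7αH-eudesm-4(15)-en-6α-yl (E)-3-(4-acetoxyphenyl)prop-2-enoate | C=C1CCC[C@]2(C)CC[C@@H](C(C)C)[C@H](OC(=O)/C=C/c3ccc(OC(C)=O)cc3)[C@@H]12 | intermediate
19 | 5αH,7αH-eudesm-4(15)-en-6α-yl (E)-3-(4-hydroxyphenyl)prop-2-enoate; (5S,6S,7S,10R) | C=C1CCC[C@]2(C)CC[C@@H](C(C)C)[C@H](OC(=O)/C=C/c3ccc(O)cc3)[C@@H]12 | target

## Step count and least certain steps

Total: 14 steps. Longest linear sequence: 13 steps (steps 1–8 and 10–14, from 1); step 9 is a one-step side branch.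

**Step 2 (key step).** The likely failures are competing cycloaddition at the isopropyl-bearing alkene, leakage through the uncatalysed pathway with the opposite orientation, and silyl transfer of the Mukaiyama–Michael type in place of ring closure. The two quinone alkenes differ only by methyl against isopropyl, and the diene is acid-labile.
Fallback: give up catalyst control of the absolute configuration. Setting out from 2 and 3, the cycloaddition is promoted by the racemic form of the same oxazaborolidinium salt, which keeps the carbonyl-coordination logic for regiochemistry. It gives 4 together with the mirror-image adduct F1. Reduction as in step 3 gives 5 together with the mirror-image hydroxy enone F2. Site isomers are removed at this stage and the racemate is resolved by preparative chromatography on a chiral stationary phase. The route is rejoined at 5.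

**Step 7.** The likely failures are loss of the silanol by β-elimination from the C5 enolate, in competition with reprotonation, and an equilibrium that does not lie fully on the trans side, because the angular methyl reduces the usual trans preference of decalones.
Fallback: equilibrate with the C4 oxygen as an alkoxide, which cannot leave. Setting out from 9, HF·pyridine gives the cis hydroxy ketone F3. KOtBu (2 equiv) in t-BuOH/THF at 0 °C holds the hydroxyl as its alkoxide, where retro-aldol opening of C4–C5 can only re-form the same ring, and equilibrates it to the trans hydroxy ketone F4. TBSOTf/2,6-lutidine then restores the silyl ether, and the route is rejoined at 10.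

**Step 3.** The likely failures are poor discrimination between the C6 and C9 carbonyls, or conjugate reduction.
Fallback: distinguish the carbonyls by enolisation instead of by hydride attack. Setting out from 4, Zn/AcOH reduces the ene-dione alkene to the ring-B-saturated dione F5 (either C7 epimer serves). KHMDS and PhNTf2 at −78 °C remove a proton from the only methylene next to a carbonyl (C8) and give the C9 enol triflate F6. Pd(OAc)2, PPh3, HCO2H and Bu3N in DMF (zerovalent palladium formed in the flask) replace the triflate by hydrogen to give the dienone F7. Hydrogenation over Pd/C saturates both alkenes and rejoins the route at 9, so steps 3–6 are bypassed.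

**Step 5.** The likely failures are incomplete condensation of hydrazine with the neopentyl C9 carbonyl, azine formation, or desilylation in the strongly basic second stage.
Fallback: deoxygenate through a thioacetal. Setting out from 6, ethane-1,2-dithiol and Zn(OTf)2 in CH2Cl2 give the C9 dithiolane F8. Raney Ni in EtOH removes the sulfur and rejoins the route at 8.

**Step 13.** The likely failures are Lewis-acid-induced β-elimination of the cinnamate from the β-acyloxy ketone, or sluggish methylenation of the hindered C4 carbonyl.
Fallback: build the methylidene before the ester. Setting out from 11: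
- 4-methoxybenzyl trichloroacetimidate with La(OTf)3 gives the C6 4-methoxybenzyl ether F9.
- Bu4NF gives the C4 alcohol F10.
- Dess–Martin periodinane gives the C4 ketone F11.
- Ph3P=CH2 (Wittig) gives the methylidene ether F12.
- DDQ in wet CH2Cl2 frees junenol F13, the same compound as A1.
- Acylation of F13 with 14 (DMAP, Et3N) rejoins the route at 18.

## Further compounds

F1 | step 2 | enantiomer of 4 | CC(C)(C)[Si](C)(C)O[C@H]1C=CC[C@@]2(C)C(=O)C=C(C(C)C)C(=O)[C@@H]12
F2 | step 2 | enantiomer of 5 | CC(C)(C)[Si](C)(C)O[C@H]1C=CC[C@@]2(C)C(=O)C=C(C(C)C)[C@@H](O)[C@@H]12
F3 | step 7 | 4α-hydroxy-5βH,7βH-15-noreudesman-6-one | O[C@@H]1CCC[C@]2(C)CC[C@H](C(C)C)C(=O)[C@H]12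
F4 | step 7 | 4α-hydroxy-5αH,7αH-15-noreudesman-6-one | O[C@@H]1CCC[C@]2(C)CC[C@@H](C(C)C)C(=O)[C@@H]12
F5 | step 3 | 4α-(tert-butyldimethylsilyloxy)-5βH,7βH-15-noreudesm-2-ene-6,9-dione | CC(C)(C)[Si](C)(C)O[C@@H]1C=CC[C@]2(C)C(=O)C[C@H](C(C)C)C(=O)[C@H]12
F6 | step 3 | 4α-(tert-butyldimethylsilyloxy)-6-oxo-5βH,7βH-15-noreudesma-2,8-dien-9-yl triflate | CC(C)(C)[Si](C)(C)O[C@@H]1C=CC[C@]2(C)C(OS(=O)(=O)C(F)(F)F)=C[C@H](C(C)C)C(=O)[C@H]12
F7 | step 3 | 4α-(tert-butyldimethylsilyloxy)-5βH,7βH-15-noreudesma-2,8-dien-6-one | CC(C)(C)[Si](C)(C)O[C@@H]1C=CC[C@]2(C)C=C[C@H](C(C)C)C(=O)[C@H]12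
F8 | step 5 | C9 ethylene dithioacetal (1,3-dithiolane) of 6 | CC(C)(C)[Si](C)(C)O[C@@H]1CCC[C@]2(C)C3(SCCS3)C[C@H](C(C)C)[C@H](O)[C@H]12
F9 | step 13 | 4α-(tert-butyldimethylsilyloxy)-6α-(4-methoxybenzyloxy)-5αH,7αH-15-noreudesmane | CC(C)(C)[Si](C)(C)O[C@@H]1CCC[C@]2(C)CC[C@@H](C(C)C)[C@H](OCc3ccc(OC)cc3)[C@@H]12
F10 | step 13 | 6α-(4-methoxybenzyloxy)-5αH,7αH-15-noreudesman-4α-ol | O[C@@H]1CCC[C@]2(C)CC[C@@H](C(C)C)[C@H](OCc3ccc(OC)cc3)[C@@H]12
F11 | step 13 | 6α-(4-methoxybenzyloxy)-5αH,7αH-15-noreudesman-4-one | O=C1CCC[C@]2(C)CC[C@@H](C(C)C)[C@H](OCc3ccc(OC)cc3)[C@@H]12
F12 | step 13 | 6α-(4-methoxybenzyloxy)-5αH,7αH-eudesm-4(15)-ene | C=C1CCC[C@]2(C)CC[C@@H](C(C)C)[C@H](OCc3ccc(OC)cc3)[C@@H]12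
F13 | step 13 | junenol, 5αH,7αH-eudesm-4(15)-en-6α-ol | C=C1CCC[C@]2(C)CC[C@@H](C(C)C)[C@H](O)[C@@H]12
A1 | alternative 1 | junenol, 5αH,7αH-eudesm-4(15)-en-6α-ol | C=C1CCC[C@]2(C)CC[C@@H](C(C)C)[C@H](O)[C@@H]12
A2 | alternative 1 | (2E,6E)-farnesyl diphosphate | CC(C)=CCC/C(C)=C/CC/C(C)=C/COP(=O)(O)OP(=O)(O)O
A3 | alternative 2 | anti-aldol adduct, 3-allyl-2-(1-hydroxy-3-methyl-2-methylidenebutyl)-3-methylcyclohexanone | C=CC[C@@]1(C)CCCC(=O)[C@@H]1[C@@H](O)C(=C)C(C)C
A4 | alternative 2 | 3-allylcyclohex-2-en-1-one | C=CCC1=CC(=O)CCC1
A5 | alternative 2 | 2-isopropylacrolein, 3-methyl-2-methylidenebutanal | C=C(C=O)C(C)C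
A6 | alternative 3 | trans-decalin silyl enol ether with a phenylsulfonyl group at C1 and a silyl ether at C6 | CC(C)(C)[Si](C)(C)OC1=CC[C@@H](S(=O)(=O)c3ccccc3)[C@]2(C)CC[C@@H](C(C)C)[C@H](O[Si](C)(C)C(C)(C)C)[C@@H]12
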